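The earlier runs and the new flask stem from a simulated flask for substances that don't exist; scatter was added.

The minute is the working unit of these flasks, and the question is how many of them the end of each run lies from its last portion.

| flask | starting complex | incoming ligand | remark | time |
|---|---|---|---|---|
| ash | 0.10 M (in portions, 4) | 0.12 M | run made earlier; portions every 0.80 min |  |
| alder | 0.40 M (in portions, 4) | 0.12 M | run made earlier; portions every 0.80 min |  |
| autumn | 0.20 M (in portions, 4) | 0.120 M | the portions of starting complex follow each other after 0.80 min, the first at the start | 40 min |
| dusk | 0.20 M (in portions, 4) | 0.120 M | the portions of starting complex follow each other after 1.5 min, the first at the start | 40 min |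
| summer | 0.20 M (in portions, 4) | 0.120 M | the portions of starting complex follow each other after 3.0 min, the first at the start | 40 min |
| noon | 0.20 M (in portions, 4) | 0.120 M | the portions of starting complex follow each other after 6.0 min, the first at the start | 40 min |

| run | time / min | complex with two exchanged / % | starting complex / % |
|---|---|---|---|
| ash | 3.00 | 24.9 | 53.5 |
| ash | 5.00 | 27.3 | 50.4 |
| ash | 8.00 | 27.1 | 50.6 |
| ash | 15.0 | 26.6 | 51.6 |
| ash | 25.0 | 25.0 | 52.5 |
| ash | 40.0 | 23.7 | 55.9 |
| alder | 3.00 | 7.0 | 81.9 |
| alder | 5.00 | 6.0 | 80.6 |
| alder | 8.00 | 6.0 | 80.6 |
| alder | 15.0 | 6.3 | 81.8 |
| alder | 25.0 | 5.8 | 81.8 |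
| alder | 40.0 | 5.6 | 81.9 |

(standard deviation of a reading: 0.5 percentage points)

- amount of complex with two exchanged at the end, in percent of the starting complex charged for autumn, dusk, summer, noon, in this order
- the shape of the row from first to last (falls, then rises / falls all the way / rises all the way / hardly changes / rises, then falls)

- "hardly changes" means that all values lie within two and a half points (for a concentration: within two and a half percent of the largest)

In the ash run the complex with two exchanged stands at 27.1 % after 8.00 min and at 23.7 % after 40.0 min. That slow fall gives 239 min, the time in which the amount falls by a factor e at that pace, the drift lifetime τ.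

The autumn flask is reckoned here in two ways. The new charge of 0.20 M is the geometric mean of the charges of ash and alder, so the first way takes the geometric mean of their last readings, 11.5 %. The second way takes the same mean of the readings at 8.00 min, 12.8 %, and lets it drift for 0.134 lifetimes, which leaves 11.2 %. They part by 0.30 percentage points, against a scatter of 0.5 points. The second way is the one that cheats: it lends the pace of ash to autumn, whose charge is larger than that of ash, while alder fell by 0.4 points over the same interval. This reckoning therefore commits to the first number for autumn.

Spacing comes next. Ash had levelled 2.60 min after its last portion, and noon has 22.0 min after its own, 8.46 times as long. So noon should level too. Taking the later last portion as extra drift, noon's delay over autumn is 15.6 min, which gives 10.8 % for noon. That is a fall of 0.73 points, inside the margin of the shape.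

The forecast gives 11.6 %, 11.4 %, 11.1 % and 10.5 %, so the row hardly changes, with “the row sags by about 1 point”. It starts near this reckoning and sags further than this reckoning, by 1.1 points.

The flasks give 12.2 %, 12.0 %, 11.7 % and 11.2 %, so the row hardly changes.

    2 incoming ligand → self-condensation product (k = 0.00670 L mol⁻¹ s⁻¹)
    complex with one exchanged + incoming ligand ⇌ leaving ligand + complex with two exchanged (K = 3.40, k = 0.230 L mol⁻¹ s⁻¹)
    starting complex + incoming ligand ⇌ leaving ligand + complex with one exchanged (K = 1.20, k = 0.190 L mol⁻¹ s⁻¹)

At the end the self-condensation product stands at 0.00955 M in autumn and 0.0132 M in noon. Carried from autumn's 12.2 % over the delay of 15.6 min, the drift lifetime gives 11.4 % for noon, and noon holds 11.2 %.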